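Put the flask beside Monday's run, which looks nearly the same: equal equivalents of L and an equal ratio of phases, but cJ at 10 mM instead of 6.7 mM, and a reading 30.0 s later.

| flask | J | L | remark | time | volume of the second phase over the first |
|---|---|---|---|---|---|
| Monday's | 6.7 mM | 2 equiv | run made earlier |  |  |
| Saturday's | 15 mM | 2 equiv | run made earlier |  |  |
| flask | 10 mM | 2.00 equiv |  | 2.5 min | 0.25 |

| run | time / s | X / % |
|---|---|---|
| Monday's | 10.0 | 3.1 |
| Monday's | 20.0 | 8.4 |
| Monday's | 30.0 | 12.9 |
| Monday's | 60.0 | 22.4 |
| Monday's | 120 | 30.8 |
| Saturday's | 10.0 | 6.1 |
| Saturday's | 30.0 | 22.6 |
| Saturday's | 60.0 | 35.4 |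
| Saturday's | 80.0 | 39.0 |
| Saturday's | 120 | 43.9 |

(each reading ± 0.3 percentage points)

- in the second phase: L; everything else is in the first
- charges count per volume of the first phase; a concentration in a rate is the amount of a species over the volume of its own phase; every rate counts per litre of the first phase
- the earlier runs hold the two phases in the same ratio of volumes as the flask asked about

- how much X there is at 2.5 min, in percent of the J charged
- the change that raises the amount of X at 2.5 min, in percent of the J charged most ("none" if none brings more than 2 percentage points) (elm / ash / none)
- amount of X at 2.5 min, in percent of the J charged, after ash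

- elm: doubling the transfer coefficient of L, all else as stated
- ash: doubling the amount of L, all else as stated

To learn what the higher charge does, we hold Saturday's run against Monday's at one time, so that time drops out of the comparison. A course first-order in J, with one rate constant held, gives equal percentages at equal times whatever the charge, yet at 120 s Saturday's run stands higher than Monday's, 43.9 % against 30.8 %. So we define the charge exponent n as the logarithm of the ratio of these percentages over the logarithm of the ratio of the charges: 0.440.

With n, Monday's last reading becomes 36.7 % at the flask's cJ, still at 120 s. Saturday's last two readings rise as time to the power 0.292, and this carries our figure for the flask to 39.2 %. Both runs hold 2 equiv, so n moves J and L together, and we take no number for elm or ash from it.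

The forecast, reckoned its own way from plateaus, gives 39.3 %, chooses ash and puts that flask at 59 %: “X then levels off well short of full conversion, and at a higher plateau for the stronger charge.”

    J ⇌ Q (K = 16.0, k = 0.00633 s⁻¹)
    D ⇌ L, rate k2*([D] - [L]/K2) per volume of the first phase (partition coefficient = 0.369, kL = 0.00710 s⁻¹)
    2 D → Z (k = 0.868 M⁻¹ s⁻¹)
    J + D → X (k = 0.774 M⁻¹ s⁻¹)

The flask gives 39.0 % against our 39.2 %. Elm adds 0.52 percentage points and ash adds 13 points, so ash stands first, and it reaches 52.2 %, lower than the forecast's figure. Now take n to the neighbour with cJ at 2.5 mM, equivalents and time held: the flask's percentage scaled by n gives 21.2 %. That neighbour ends at 19.0 % of X, with 29 % of its J still unbound.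

The earlier runs and the new flask come from a simulation for substances that don't exist, noise included.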